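**Retrosynthetic overview**

- The strategy rests on the cis A/B ring fusion: the methyl on quaternary C10 and H-5 lie on the same face, C10 is bonded to the tetrasubstituted C8=C9 alkene of ring B, and ring A (C1–C5, C10, gem-dimethyl C4, stereocentre C5) is the ring of (R)-α-ionone.
- Side chain, made last: C15=C16 by Horner–Wadsworth–Emmons olefination of enal 30 with butenolide phosphonate 33; the C13 hydroxymethyl by syn-carbocupration of ynoate 20; C11–C12 by propargylation of allylic bromide 14.
- Ring B: the C9–C10 bond by intramolecular Heck cyclisation of (Z)-iodoenoate 10, with C5 relaying its configuration to C10.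
- Iodoenoate 10: syn-carbocupration of methyl but-2-ynoate by the C7 alkylcopper from (R)-α-ionone (conjugate reduction, haloform cleavage, decarboxylative iodination), then iodine capture.
- Ring order: ring A from the chiral pool, ring B in step 5, the butenolide ring brought in intact in step 18.

Key step: step 5

Remark: (R)-α-ionone is taken as available in high enantiomeric purity. Carbons are numbered as in labdanes (ring A C1–C5 and C10, ring B C5–C10, side chain C11–C16 outward from C9). "Bic" stands for the (4aR,8aS)-2,5,5,8a-tetramethyl-3,4,4a,5,6,7,8,8a-octahydronaphthalen-1-yl group, in which the 8a-methyl (on C10) and 4a-H (on C5) are cis.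

**Route**

Step 1
Reactants: 1 (R)-α-ionone, (3E)-4-[(1R)-2,6,6-trimethylcyclohex-2-en-1-yl]but-3-en-2-one
Product: 2 4-[(1R)-2,6,6-trimethylcyclohex-2-en-1-yl]butan-2-one
Conditions: [(Ph3P)CuH]6 (2 mol%), PhMe2SiH, t-BuOH, toluene, rt
Reagents that add atoms: none
Why: Catalytic copper hydride conjugate reduction, in which phosphine-ligated CuH delivers hydride 1,4 to the enone and tert-butanol protonates the copper enolate, should leave the isolated trisubstituted ring alkene and the C5 centre untouched because the medium is never basic enough to deprotonate C5.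

Step 2
Reactants: 2 4-[(1R)-2,6,6-trimethylcyclohex-2-en-1-yl]butan-2-one
Product: 3 3-[(1R)-2,6,6-trimethylcyclohex-2-en-1-yl]propanoic acid
Conditions: Br2, aq. NaOH, 0 °C (gives NaOBr); then 2, 1,4-dioxane, 0 °C → rt; Na2SO3; 1 M HCl to pH 3, 0 °C
Reagents that add atoms: sodium hydroxide, [Na+].[OH-]
Why: Haloform reaction, in which exhaustive α-bromination of the methyl ketone and hydroxide cleavage of the tribromomethyl ketone give the carboxylate, while hypobromite in excess alkali is not electrophilic enough to attack the ring alkene and C5 is remote from any acidic position.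

Step 3
Reactants: 3 3-[(1R)-2,6,6-trimethylcyclohex-2-en-1-yl]propanoic acid
Product: 5 (6R)-6-(2-iodoethyl)-1,5,5-trimethylcyclohex-1-ene, via Barton ester 4 (not isolated)
Conditions: 1-hydroxypyridine-2(1H)-thione, DCC, DMAP (cat.), CH2Cl2, 0 °C → rt, dark; then CHI3, PhH, hν (tungsten lamp), rt → 40 °C
Reagents that add atoms: iodoform, IC(I)I; 1-hydroxypyridine-2(1H)-thione, ON1C=CC=CC1=S (atoms only in intermediate 4)
Why: Barton decarboxylative iodination, in which the thiohydroxamate ester fragments under visible light to the primary C7 radical that takes iodine from iodoform faster than it can add to the ring alkene (only 4-exo or 5-endo modes are open), removes one carbon without acid or electrophilic halogen near the ring alkene.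

Step 4
Reactants: 5 (6R)-6-(2-iodoethyl)-1,5,5-trimethylcyclohex-1-ene; 6 methyl but-2-ynoate
Product: 10 methyl (2Z)-2-iodo-3-methyl-5-[(1R)-2,6,6-trimethylcyclohex-2-en-1-yl]pent-2-enoate, via alkylmagnesium iodide 7 (not isolated), via alkylcopper 8 (not isolated), via vinylcopper adduct 9 (not isolated)
Conditions: Mg, Et2O, rt; CuBr·SMe2 (1 equiv), THF, −45 °C; 6, −78 °C; I2 in THF, −78 °C
Reagents that add atoms: iodine, II; magnesium, [Mg] (atom only in intermediate 7); CuBr·SMe2, [Cu]Br.CSC (copper only in intermediates 8 and 9)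
Why: Syn-carbocupration of an ynoate by an alkylcopper–magnesium halide reagent places C7 on the methyl-bearing β-carbon C8 and copper on C9 on the same side, and iodinolysis of the α-cuprio enoate at −78 °C goes with retention, so iodine should end cis to C7 (Z).

Step 5
Reactants: 10 methyl (2Z)-2-iodo-3-methyl-5-[(1R)-2,6,6-trimethylcyclohex-2-en-1-yl]pent-2-enoate
Product: 11 methyl (4aR,8aS)-2,5,5,8a-tetramethyl-3,4,4a,5,6,8a-hexahydronaphthalene-1-carboxylate
Conditions: Pd(OAc)2 (10 mol%), PPh3 (30 mol%), Ag2CO3 (1.5 equiv), degassed MeCN, 80 °C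
Reagents that add atoms: none
Why: Zerovalent palladium, formed from Pd(OAc)2 and PPh3, inserts into the C9–I bond with retention of the Z geometry, so the divalent vinylpalladium centre sits cis to C7 and can fold over ring A, and Ag2CO3 removes iodide to give a cationic palladium that binds the hindered C10=C1 alkene. Ring B (C5–C6–C7–C8–C9–C10) then closes by 6-exo-trig syn-carbopalladation with C9 bonding to the fully substituted C10, the closest known reaction type being the intramolecular Heck cyclisation that builds quaternary carbons in cis-fused decalins. The new stereocentre C10 is controlled by the existing C5 centre, because the C6–C7–C8 tether can deliver C9 only to the alkene face on which C6 stands, which puts C9 cis to C6 and the C10 methyl cis to H-5. C10 carries no hydrogen, so palladium on C1 can leave only by syn β-hydride elimination toward C2, giving the C1=C2 alkene and leaving the tetrasubstituted C8=C9 enoate where it was formed. The step needs regioselectivity (6-exo at C10 over 7-endo at C1), secured by the six-membered transition state, and face selectivity, secured by the short tether; the neutral conditions form no C10 cation, so the ring alkene cannot drift to C5=C10 and erase the C5 centre.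

Step 6
Reactants: 11 methyl (4aR,8aS)-2,5,5,8a-tetramethyl-3,4,4a,5,6,8a-hexahydronaphthalene-1-carboxylate
Product: 12 methyl (4aR,8aS)-2,5,5,8a-tetramethyl-3,4,4a,5,6,7,8,8a-octahydronaphthalene-1-carboxylate
Conditions: TsNHNH2 (excess), NaOAc, DME/H2O, reflux
Reagents that add atoms: none
Why: Diimide reduction, with diimide formed by thermal fragmentation of the sulfonylhydrazide, transfers hydrogen syn to the cis-disubstituted C1=C2 alkene and should be inert toward the tetrasubstituted, ester-conjugated C8=C9 alkene; no stereocentre is affected.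

Step 7
Reactants: 12 methyl (4aR,8aS)-2,5,5,8a-tetramethyl-3,4,4a,5,6,7,8,8a-octahydronaphthalene-1-carboxylate
Product: 13 (Bic)methanol
Conditions: i-Bu2AlH (2.5 equiv), CH2Cl2, −78 → 0 °C; aq. potassium sodium tartrate
Reagents that add atoms: none
Why: Aluminium hydride 1,2-reduction of the hindered conjugated ester with excess i-Bu2AlH should give the primary allylic alcohol without touching the tetrasubstituted alkene.

Step 8
Reactants: 13 (Bic)methanol
Product: 14 (4aR,8aS)-1-(bromomethyl)-2,5,5,8a-tetramethyl-3,4,4a,5,6,7,8,8a-octahydronaphthalene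
Conditions: PBr3 (0.4 equiv), pyridine (cat.), Et2O, −10 → 0 °C; used at once
Reagents that add atoms: phosphorus tribromide, BrP(Br)Br
Why: Bromination of a primary allylic alcohol with PBr3 proceeds through the phosphite ester by SN2 displacement, and allylic transposition is disfavoured because it would give a tertiary bromide with a less substituted exocyclic alkene.

Step 9
Reactants: 14 (4aR,8aS)-1-(bromomethyl)-2,5,5,8a-tetramethyl-3,4,4a,5,6,7,8,8a-octahydronaphthalene; 15 1-(trimethylsilyl)propyne
Product: 17 trimethyl[4-(Bic)but-1-yn-1-yl]silane, via lithiated silylpropyne 16 (not isolated)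
Conditions: 15, n-BuLi, THF, −78 → −20 °C; then 14, THF, −78 °C → rt
Reagents that add atoms: n-butyllithium, [Li]CCCC (lithium only in intermediate 16)
Why: Propargylic lithiation of the silylpropyne followed by SN2 alkylation with the primary allylic bromide forms C11–C12, the silyl group steering reaction to the propargylic terminus and the tetrasubstituted C8 blocking SN2′ attack.

Step 10
Reactants: 17 trimethyl[4-(Bic)but-1-yn-1-yl]silane
Product: 18 4-(Bic)but-1-yne
Conditions: K2CO3 (cat.), MeOH/THF, rt
Reagents that add atoms: none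
Why: Base-catalysed methanolysis of the alkynyl C–Si bond (protodesilylation) should free the terminal alkyne without affecting any other group.

Step 11
Reactants: 18 4-(Bic)but-1-yne
Product: 20 methyl 5-(Bic)pent-2-ynoate, via lithium acetylide 19 (not isolated)
Conditions: n-BuLi, THF, −78 °C; ClCO2Me, −78 → 0 °C
Reagents that add atoms: methyl chloroformate, COC(Cl)=O; n-butyllithium, [Li]CCCC (lithium only in intermediate 19)
Why: Deprotonation of the terminal alkyne and acylation of the lithium acetylide with a chloroformate (acetylide carboxylation) gives the ynoate that carries C15.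

Step 12
Reactants: 21 4-methoxybenzyl alcohol; 22 tributyl(iodomethyl)stannane
Product: 24 tributyl{[(4-methoxybenzyl)oxy]methyl}stannane, via sodium alkoxide 23 (not isolated)
Conditions: 21, NaH, THF, 0 °C; then 22, 0 °C → rt
Reagents that add atoms: sodium hydride, [Na+].[H-] (sodium only in intermediate 23)
Why: Williamson ether synthesis, in which the alkoxide displaces iodide from the unhindered iodomethyl carbon of the stannane.

Step 13
Reactants: 24 tributyl{[(4-methoxybenzyl)oxy]methyl}stannane; 20 methyl 5-(Bic)pent-2-ynoate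
Product: 28 methyl (2E)-3-{[(4-methoxybenzyl)oxy]methyl}-5-(Bic)pent-2-enoate, via alkoxymethyllithium 25 (not isolated), via lithium dialkylcuprate 26 (not isolated), via vinylcuprate adduct 27 (not isolated)
Conditions: 24 (2.2 equiv), n-BuLi (2.2 equiv), THF, −78 °C; CuBr·SMe2 (1.1 equiv), −78 °C; 20, −78 °C; MeOH then aq. NH4Cl, −78 °C → rt
Reagents that add atoms: n-butyllithium, [Li]CCCC (lithium only in intermediates 25 to 27); CuBr·SMe2, [Cu]Br.CSC (copper only in intermediates 26 and 27)
Why: Tin–lithium exchange gives the α-alkoxymethyllithium, whose lithium cuprate adds syn across the ynoate (carbocupration) with the alkoxymethyl group going to the β-carbon C13, and protonation at −78 °C with retention puts the new CH2O group trans to the ester, which fixes the 13E geometry.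

Step 14
Reactants: 28 methyl (2E)-3-{[(4-methoxybenzyl)oxy]methyl}-5-(Bic)pent-2-enoate
Product: 29 (2E)-3-{[(4-methoxybenzyl)oxy]methyl}-5-(Bic)pent-2-en-1-ol
Conditions: i-Bu2AlH (2.5 equiv), CH2Cl2, −78 °C; aq. potassium sodium tartrate
Reagents that add atoms: none
Why: Aluminium hydride 1,2-reduction of the enoate gives the allylic alcohol and should leave the benzyl-type ether and both alkenes unchanged.

Step 15
Reactants: 29 (2E)-3-{[(4-methoxybenzyl)oxy]methyl}-5-(Bic)pent-2-en-1-ol
Product: 30 (2E)-3-{[(4-methoxybenzyl)oxy]methyl}-5-(Bic)pent-2-enal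
Conditions: MnO2 (excess), CH2Cl2, rt
Reagents that add atoms: none
Why: Allylic oxidation with MnO2 is selective for the primary allylic alcohol under neutral heterogeneous conditions and should not isomerise the trisubstituted alkene.

Step 16
Reactants: 31 4-methylfuran-2(5H)-one
Product: 32 4-(bromomethyl)furan-2(5H)-one
Conditions: NBS, AIBN (cat.), PhCF3, reflux
Reagents that add atoms: N-bromosuccinimide, BrN1C(=O)CCC1=O
Why: Wohl–Ziegler radical bromination at the allylic methyl group, whose radical is stabilised by conjugation with the butenolide alkene.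

Step 17
Reactants: 32 4-(bromomethyl)furan-2(5H)-one
Product: 33 diethyl [(5-oxo-2,5-dihydrofuran-3-yl)methyl]phosphonate
Conditions: P(OEt)3, toluene, 110 °C
Reagents that add atoms: triethyl phosphite, CCOP(OCC)OCC
Why: Michaelis–Arbuzov reaction of the primary allylic bromide with the phosphite, driven by loss of bromoethane.

Step 18
Reactants: 33 diethyl [(5-oxo-2,5-dihydrofuran-3-yl)methyl]phosphonate; 30 (2E)-3-{[(4-methoxybenzyl)oxy]methyl}-5-(Bic)pent-2-enal
Product: 35 4-[(1E,3E)-4-{[(4-methoxybenzyl)oxy]methyl}-6-(Bic)hexa-1,3-dien-1-yl]furan-2(5H)-one, via lithiated phosphonate 34 (not isolated)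
Conditions: 33, LiN(SiMe3)2, THF, −78 °C; then 30, −78 → 0 °C
Reagents that add atoms: LiN(SiMe3)2, [Li]N([Si](C)(C)C)[Si](C)(C)C (lithium only in intermediate 34)
Why: Horner–Wadsworth–Emmons olefination, in which the phosphonate-stabilised carbanion adds to the enal through its phosphorus-bearing carbon and the oxaphosphetane collapses to the E alkene C15=C16, completing the conjugated triene.

Step 19
Reactants: 35 4-[(1E,3E)-4-{[(4-methoxybenzyl)oxy]methyl}-6-(Bic)hexa-1,3-dien-1-yl]furan-2(5H)-one
Product: 36 4-[(1E,3E)-4-(hydroxymethyl)-6-(Bic)hexa-1,3-dien-1-yl]furan-2(5H)-one (CNP0232848.3)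
Conditions: DDQ (1.2 equiv), CH2Cl2/pH 7 phosphate buffer, 0 °C
Reagents that add atoms: none
Why: Oxidative cleavage of the 4-methoxybenzyl ether by DDQ (electron transfer from the electron-rich arene, then hydrolysis of the oxocarbenium ion) in buffered wet dichloromethane should spare the electron-poor triene lactone and the isolated tetrasubstituted alkene.

**Compound list** (Bic as defined in the remark)

1 | (R)-α-ionone, (3E)-4-[(1R)-2,6,6-trimethylcyclohex-2-en-1-yl]but-3-en-2-one | CC(=O)/C=C/[C@H]1C(C)=CCCC1(C)C | starting material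
2 | 4-[(1R)-2,6,6-trimethylcyclohex-2-en-1-yl]butan-2-one | CC(=O)CC[C@H]1C(C)=CCCC1(C)C | intermediate
3 | 3-[(1R)-2,6,6-trimethylcyclohex-2-en-1-yl]propanoic acid | OC(=O)CC[C@H]1C(C)=CCCC1(C)C | intermediate
4 | 2-thioxopyridin-1(2H)-yl 3-[(1R)-2,6,6-trimethylcyclohex-2-en-1-yl]propanoate (Barton ester) | S=C1C=CC=CN1OC(=O)CC[C@H]1C(C)=CCCC1(C)C | intermediate
5 | (6R)-6-(2-iodoethyl)-1,5,5-trimethylcyclohex-1-ene | ICC[C@H]1C(C)=CCCC1(C)C | intermediate
6 | methyl but-2-ynoate | CC#CC(=O)OC | starting material
7 | {2-[(1R)-2,6,6-trimethylcyclohex-2-en-1-yl]ethyl}magnesium iodide | I[Mg]CC[C@H]1C(C)=CCCC1(C)C | intermediate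
8 | {2-[(1R)-2,6,6-trimethylcyclohex-2-en-1-yl]ethyl}copper | [Cu]CC[C@H]1C(C)=CCCC1(C)C | intermediate
9 | methyl (2Z)-2-cuprio-3-methyl-5-[(1R)-2,6,6-trimethylcyclohex-2-en-1-yl]pent-2-enoate (copper cis to C7) | COC(=O)/C([Cu])=C(\C)CC[C@H]1C(C)=CCCC1(C)C | intermediate
10 | methyl (2Z)-2-iodo-3-methyl-5-[(1R)-2,6,6-trimethylcyclohex-2-en-1-yl]pent-2-enoate | COC(=O)/C(I)=C(\C)CC[C@H]1C(C)=CCCC1(C)C | intermediate
11 | methyl (4aR,8aS)-2,5,5,8a-tetramethyl-3,4,4a,5,6,8a-hexahydronaphthalene-1-carboxylate (cis-fused) | CC1=C(C(=O)OC)[C@@]2(C)C=CCC(C)(C)[C@H]2CC1 | intermediate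
12 | methyl (4aR,8aS)-2,5,5,8a-tetramethyl-3,4,4a,5,6,7,8,8a-octahydronaphthalene-1-carboxylate | CC1=C(C(=O)OC)[C@@]2(C)CCCC(C)(C)[C@H]2CC1 | intermediate
13 | (Bic)methanol | CC1=C(CO)[C@@]2(C)CCCC(C)(C)[C@H]2CC1 | intermediate
14 | (4aR,8aS)-1-(bromomethyl)-2,5,5,8a-tetramethyl-3,4,4a,5,6,7,8,8a-octahydronaphthalene | CC1=C(CBr)[C@@]2(C)CCCC(C)(C)[C@H]2CC1 | intermediate
15 | 1-(trimethylsilyl)propyne | CC#C[Si](C)(C)C | starting material
16 | [3-(trimethylsilyl)prop-2-yn-1-yl]lithium | [Li]CC#C[Si](C)(C)C | intermediate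
17 | trimethyl[4-(Bic)but-1-yn-1-yl]silane | CC1=C(CCC#C[Si](C)(C)C)[C@@]2(C)CCCC(C)(C)[C@H]2CC1 | intermediate
18 | 4-(Bic)but-1-yne | CC1=C(CCC#C)[C@@]2(C)CCCC(C)(C)[C@H]2CC1 | intermediate
19 | [4-(Bic)but-1-yn-1-yl]lithium | CC1=C(CCC#C[Li])[C@@]2(C)CCCC(C)(C)[C@H]2CC1 | intermediate
20 | methyl 5-(Bic)pent-2-ynoate | CC1=C(CCC#CC(=O)OC)[C@@]2(C)CCCC(C)(C)[C@H]2CC1 | intermediate
21 | 4-methoxybenzyl alcohol | COc1ccc(CO)cc1 | starting material
22 | tributyl(iodomethyl)stannane | CCCC[Sn](CCCC)(CCCC)CI | starting material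
23 | sodium (4-methoxyphenyl)methanolate | [Na+].[O-]Cc1ccc(OC)cc1 | intermediate
24 | tributyl{[(4-methoxybenzyl)oxy]methyl}stannane | CCCC[Sn](CCCC)(CCCC)COCc1ccc(OC)cc1 | intermediate
25 | {[(4-methoxybenzyl)oxy]methyl}lithium | [Li]COCc1ccc(OC)cc1 | intermediate
26 | lithium bis{[(4-methoxybenzyl)oxy]methyl}cuprate | [Li+].COc1ccc(COC[Cu-]COCc2ccc(OC)cc2)cc1 | intermediate
27 | lithium {(2Z)-1-methoxy-3-{[(4-methoxybenzyl)oxy]methyl}-1-oxo-5-(Bic)pent-2-en-2-yl}{[(4-methoxybenzyl)oxy]methyl}cuprate (copper cis to the new CH2O group) | [Li+].CC1=C(CC/C(COCc3ccc(OC)cc3)=C(/[Cu-]COCc3ccc(OC)cc3)C(=O)OC)[C@@]2(C)CCCC(C)(C)[C@H]2CC1 | intermediate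
28 | methyl (2E)-3-{[(4-methoxybenzyl)oxy]methyl}-5-(Bic)pent-2-enoate | CC1=C(CC/C(COCc3ccc(OC)cc3)=C\C(=O)OC)[C@@]2(C)CCCC(C)(C)[C@H]2CC1 | intermediate
29 | (2E)-3-{[(4-methoxybenzyl)oxy]methyl}-5-(Bic)pent-2-en-1-ol | CC1=C(CC/C(COCc3ccc(OC)cc3)=C\CO)[C@@]2(C)CCCC(C)(C)[C@H]2CC1 | intermediate
30 | (2E)-3-{[(4-methoxybenzyl)oxy]methyl}-5-(Bic)pent-2-enal | CC1=C(CC/C(COCc3ccc(OC)cc3)=C\C=O)[C@@]2(C)CCCC(C)(C)[C@H]2CC1 | intermediate
31 | 4-methylfuran-2(5H)-one | CC1=CC(=O)OC1 | starting material
32 | 4-(bromomethyl)furan-2(5H)-one | BrCC1=CC(=O)OC1 | intermediate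
33 | diethyl [(5-oxo-2,5-dihydrofuran-3-yl)methyl]phosphonate | CCOP(=O)(OCC)CC1=CC(=O)OC1 | intermediate
34 | lithium salt of 33, carbanion at the phosphorus-bearing carbon | [Li+].CCOP(=O)(OCC)[CH-]C1=CC(=O)OC1 | intermediate
35 | 4-[(1E,3E)-4-{[(4-methoxybenzyl)oxy]methyl}-6-(Bic)hexa-1,3-dien-1-yl]furan-2(5H)-one | CC1=C(CC/C(COCc3ccc(OC)cc3)=C\C=C\C4=CC(=O)OC4)[C@@]2(C)CCCC(C)(C)[C@H]2CC1 | intermediate
36 | 4-[(1E,3E)-4-(hydroxymethyl)-6-(Bic)hexa-1,3-dien-1-yl]furan-2(5H)-one (CNP0232848.3) | CC1=C(CC/C(=C\C=C\C2=CC(=O)OC2)CO)[C@@]2(C)CCCC(C)(C)[C@H]2CC1 | target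

**Totals**

Total step count: 19 (steps 12, 16 and 17 prepare reagents).
Longest linear sequence: 16 steps (steps 1–11, 13–15, 18 and 19, from (R)-α-ionone).

**Steps most likely to fail**

Step 5 (Heck closure). The vinylpalladium intermediate may fail to insert into the hindered trisubstituted ring alkene at its fully substituted carbon, so that protodeiodination or 7-endo closure at C1 takes over. The fallback sets out from 10 and comes back at 12. A tin hydride mediated radical cyclisation (Bu3SnH, AIBN, PhH, 80 °C, slow addition) should let the C9 vinyl radical attack C10 in the 6-exo mode from the tether face; the C1 radical is then reduced by the stannane. This gives the ring A saturated ester 12 directly and makes step 6 unnecessary; no new compound arises (F0).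

Step 4 (carbocupration and iodine capture). The monoalkylcopper may add sluggishly to the β-methyl ynoate, Wurtz coupling may consume the iodide during Grignard formation, or the alkene geometry may erode through the allenoate form of 9 before iodine capture. The fallback sets out from 2 and comes back at 11. Trimethyl phosphonoacetate is brominated (NaH, Br2, THF, 0 °C) to methyl bromo(dimethoxyphosphoryl)acetate F1. Its sodium salt olefinates ketone 2 (NaH, DME, reflux; Horner–Wadsworth–Emmons) to give methyl (2Z)-2-bromo-3-methyl-5-[(1R)-2,6,6-trimethylcyclohex-2-en-1-yl]pent-2-enoate F2 together with its E isomer, which cannot cyclise and is removed by chromatography. F2 is then closed under the conditions of step 5 (100 °C) to give 11. This bypasses steps 2–4 but gives up control of the alkene geometry.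

Step 18 (olefination with the butenolide phosphonate). Phosphonate 33 may be deprotonated at the ring CH2 of the butenolide instead of the exocyclic carbon, the dienolate may attack through its γ-position, or the base may isomerise enal 30. The fallback sets out from 30 and comes back at 35. Takai–Utimoto boron olefination of 30 (2-(dichloromethyl)-4,4,5,5-tetramethyl-1,3,2-dioxaborolane, CrCl2, LiI, THF, rt) should give 2-[(1E,3E)-4-{[(4-methoxybenzyl)oxy]methyl}-6-(Bic)hexa-1,3-dien-1-yl]-4,4,5,5-tetramethyl-1,3,2-dioxaborolane F3. Suzuki–Miyaura coupling of F3 with commercial 4-bromofuran-2(5H)-one (PdCl2(dppf) cat., K3PO4, THF/H2O, 50 °C) then forms the C16–butenolide bond and gives 35 without any butenolide carbanion.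

**Further compounds**

F0 | step 5 | none | none
F1 | step 4 | methyl bromo(dimethoxyphosphoryl)acetate | COC(=O)C(Br)P(=O)(OC)OC
F2 | step 4 | methyl (2Z)-2-bromo-3-methyl-5-[(1R)-2,6,6-trimethylcyclohex-2-en-1-yl]pent-2-enoate | COC(=O)/C(Br)=C(\C)CC[C@H]1C(C)=CCCC1(C)C
F3 | step 18 | 2-[(1E,3E)-4-{[(4-methoxybenzyl)oxy]methyl}-6-(Bic)hexa-1,3-dien-1-yl]-4,4,5,5-tetramethyl-1,3,2-dioxaborolane | CC1=C(CC/C(COCc3ccc(OC)cc3)=C\C=C\B4OC(C)(C)C(C)(C)O4)[C@@]2(C)CCCC(C)(C)[C@H]2CC1
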